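The plan rests on cutting N1'–C2' in the pyrrole ring (ring C) of the N-linked indole. The feature exploited is that N1' is bonded to two arene carbons, C7a' of ring D (benzene ring of that indole) and the sterically congested C4 of ring A (benzene ring of the NH indole). Such a nitrogen can enter as a plain diarylamine made by SNAr, which avoids coupling two hindered indoles. One oxidative amination of an ortho vinyl group by divalent palladium then forms N1'–C2', closes ring C and aromatises it. The precursor is a 2-vinyl diarylamine already carrying the C5 and C5' bromines, the methoxy group and a nitro group, from which pyrrole ring B is later grown.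

Key step: step 4

Assumption: the target string fixes no configuration at the hindered C4–N1' axis, so axial chirality is not controlled and the product is taken as the racemate if rotation is slow.

Atom mapping: in 2 the carbon bearing NH2 becomes C4, the brominated carbon C5, the methoxy carbon C7 and the nitro carbon C7a. The free CH between NH2 and NO2 becomes C3a. In 3 the fluorinated carbon becomes C7a', the formyl carbon C3' and the brominated carbon C5'.

Step 1
Reactants: 1 4-methoxy-3-nitroaniline
Product: 2 2-bromo-4-methoxy-5-nitroaniline
Conditions: NBS (1.0 equiv), MeCN, 0 °C to rt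
Reagents that add atoms: N-bromosuccinimide, O=C1CCC(=O)N1Br
Why: Electrophilic aromatic bromination is steered by the amino group, whose para position is blocked by methoxy and whose other ortho position is wedged between NH2 and NO2, so bromine should enter at the open ortho carbon (para to nitro, the future C5).

Step 2
Reactants: 2 2-bromo-4-methoxy-5-nitroaniline; 3 5-bromo-2-fluorobenzaldehyde
Product: 4 5-bromo-2-[(2-bromo-4-methoxy-5-nitrophenyl)amino]benzaldehyde
Conditions: Cs2CO3 (2.5 equiv), 3 (1.2 equiv), DMSO, 90 °C, argon; work-up with dilute aq HCl
Reagents that add atoms: none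
Why: Nucleophilic aromatic substitution by addition–elimination: the ortho formyl group stabilises the Meisenheimer adduct and fluoride is the best leaving group on offer, so the carbonate-activated aniline should displace F faster than it attacks the nitro-activated C–Br of another molecule of 2, and any imine formed reversibly at the aldehyde still undergoes the same substitution and is hydrolysed back to 4 in the acidic work-up.

Step 3
Reactants: 4 5-bromo-2-[(2-bromo-4-methoxy-5-nitrophenyl)amino]benzaldehyde
Product: 5 2-bromo-N-(4-bromo-2-vinylphenyl)-4-methoxy-5-nitroaniline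
Conditions: MePPh3Br (3.0 equiv), KOtBu (2.9 equiv), THF, 0 °C to rt
Reagents that add atoms: methyltriphenylphosphonium bromide, C[P+](c1ccccc1)(c1ccccc1)c1ccccc1.[Br-]
Why: Wittig methylenation, in which the surplus ylide covers deprotonation of the acidic diarylamine N–H, the slight deficit of base leaves no free alkoxide to attack the nitro-activated bromide, and nitro and aryl bromide groups are inert to the ylide at this temperature.

Step 4
Reactants: 5 2-bromo-N-(4-bromo-2-vinylphenyl)-4-methoxy-5-nitroaniline
Product: 6 5-bromo-1-(2-bromo-4-methoxy-5-nitrophenyl)-1H-indole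
Conditions: PdCl2(MeCN)2 (10 mol %), 1,4-benzoquinone (1.5 equiv), LiCl (10 equiv), THF, 65 °C, argon
Reagents that add atoms: none
Why: The electrophilic PdCl2 unit (divalent palladium) π-binds the vinyl group, the N–H nitrogen attacks the CH2 terminus (future C2') with loss of HCl to leave a benzylic C3'–Pd σ-bond, and syn elimination of Pd–H with one of the two C2' hydrogens furnishes the aromatic pyrrole directly, without any later double-bond shift; benzoquinone plus the liberated HCl then turns zerovalent palladium back into PdCl2. The closest known reaction is the Hegedus indole synthesis, an intramolecular aza-Wacker oxidative amination that is established for 2-vinylanilines, bromoarene-bearing ones included. Ring C closes in the 5-endo-trig mode, since attack at the internal alkene carbon would be a 4-exo closure to a strained benzazetine. No stereocentre is formed. The selectivity required is alkene activation in preference to insertion into C–Br, above all the C–Br that is ortho to nitrogen and para to nitro, where insertion would start an intramolecular Heck closure to acridine- or dibenzazepine-type rings; the phosphine-free and base-free medium, the chloride excess and the surplus quinone keep zerovalent palladium short-lived. The electron-poor bromonitroaryl group makes the nitrogen too weakly basic to tie up the catalyst, yet it stays a better nucleophile than the sulfonamides usually cyclised this way.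

Step 5
Reactants: 6 5-bromo-1-(2-bromo-4-methoxy-5-nitrophenyl)-1H-indole; 7 vinylmagnesium bromide
Product: 9 5-bromo-4-(5-bromo-1H-indol-1-yl)-7-methoxy-1H-indole, via nitrosoarene 8 (not isolated)
Conditions: CH2=CHMgBr (3.5 equiv), THF, −45 °C; sat. aq NH4Cl quench
Reagents that add atoms: vinylmagnesium bromide (7), C=C[Mg]Br
Why: Bartoli indole synthesis: one equivalent of 7 takes the nitro group down to nitrosoarene 8, a second adds to the nitroso oxygen and the ortho methoxy group pushes the [3,3]-sigmatropic shift onto the only free ortho carbon (future C3a), a third serves as base for ring closure and aromatisation, while aryl bromides do not undergo exchange with a vinyl Grignard reagent at this temperature.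

Step 6
Reactants: 9 5-bromo-4-(5-bromo-1H-indol-1-yl)-7-methoxy-1H-indole
Product: 10 Rivularin B, 3,5-dibromo-4-(3,5-dibromo-1H-indol-1-yl)-7-methoxy-1H-indole
Conditions: NBS (2.05 equiv), DMF, 0 °C, dark
Reagents that add atoms: N-bromosuccinimide, O=C1CCC(=O)N1Br
Why: Electrophilic bromination of indoles at their β-positions: C3 of ring B and C3' of ring C are the two enamine-type carbons, so two equivalents of NBS at low temperature should be consumed there before C2, C2' or C6 react.

Compound list
1 | 4-methoxy-3-nitroaniline | COc1ccc(N)cc1[N+](=O)[O-] | starting material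
2 | 2-bromo-4-methoxy-5-nitroaniline | COc1cc(Br)c(N)cc1[N+](=O)[O-] | intermediate
3 | 5-bromo-2-fluorobenzaldehyde | O=Cc1cc(Br)ccc1F | starting material
4 | 5-bromo-2-[(2-bromo-4-methoxy-5-nitrophenyl)amino]benzaldehyde | COc1cc(Br)c(Nc2ccc(Br)cc2C=O)cc1[N+](=O)[O-] | intermediate
5 | 2-bromo-N-(4-bromo-2-vinylphenyl)-4-methoxy-5-nitroaniline | COc1cc(Br)c(Nc2ccc(Br)cc2C=C)cc1[N+](=O)[O-] | intermediate
6 | 5-bromo-1-(2-bromo-4-methoxy-5-nitrophenyl)-1H-indole | COc1cc(Br)c(-n2ccc3cc(Br)ccc32)cc1[N+](=O)[O-] | intermediate
7 | vinylmagnesium bromide | C=C[Mg]Br | starting material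
8 | 5-bromo-1-(2-bromo-4-methoxy-5-nitrosophenyl)-1H-indole (nitrosoarene, not isolated) | COc1cc(Br)c(-n2ccc3cc(Br)ccc32)cc1N=O | intermediate
9 | 5-bromo-4-(5-bromo-1H-indol-1-yl)-7-methoxy-1H-indole | COc1cc(Br)c(-n2ccc3cc(Br)ccc32)c2cc[nH]c12 | intermediate
10 | Rivularin B, 3,5-dibromo-4-(3,5-dibromo-1H-indol-1-yl)-7-methoxy-1H-indole | COc1cc(Br)c(-n2cc(Br)c3cc(Br)ccc32)c2c(Br)c[nH]c12 | target

Total step count: 6
Longest linear sequence: 6 steps (1 to 10)

Steps most likely to fail

Step 4. Aminopalladation by the crowded, weakly nucleophilic nitrogen may be slow, and the catalyst may precipitate as metal. Transient zerovalent palladium may also insert into the nitro-activated C–Br bond and trigger a Heck-type ring closure. The fallback closes the same N1'–C2' bond without palladium and without an oxidant. It sets out from aldehyde 4. A Wittig reaction with (methoxymethyl)triphenylphosphonium chloride and KOtBu in THF at 0 °C should give the enol ether 2-bromo-N-[4-bromo-2-(2-methoxyvinyl)phenyl]-4-methoxy-5-nitroaniline F1 as an E/Z mixture. Catalytic p-toluenesulfonic acid in THF at 50 °C should protonate the enol ether. The diarylamine nitrogen then adds to the oxocarbenium carbon, methanol is lost, and the route is rejoined at 6.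

Step 5. The nitro group may be over-reduced to aniline-type products. The Grignard reagent may add to the electron-poor ring, and the sigmatropic shift onto a carbon flanked by the bulky N-indolyl group may be slow. The fallback replaces the one-pot indolisation by an ortho-halogenation, alkynylation and cyclisation sequence. It sets out from 6. One equivalent of NBS in DMF at 0 °C should give 3,5-dibromo-1-(2-bromo-4-methoxy-5-nitrophenyl)-1H-indole F2, which blocks the reactive C3' position with a bromine that the target needs anyway. Iron powder and NH4Cl in aqueous ethanol at 70 °C should reduce the nitro group to 4-bromo-5-(3,5-dibromo-1H-indol-1-yl)-2-methoxyaniline F3. N-Iodosuccinimide in MeCN should iodinate the only free position ortho to NH2 and give 4-bromo-3-(3,5-dibromo-1H-indol-1-yl)-2-iodo-6-methoxyaniline F4. Sonogashira coupling with trimethylsilylacetylene (PdCl2(PPh3)2, CuI, Et3N, rt) should occur at C–I only and give 4-bromo-3-(3,5-dibromo-1H-indol-1-yl)-6-methoxy-2-[(trimethylsilyl)ethynyl]aniline F5. CuI in DMF at 100 °C should close ring B with loss of silicon to give 5-bromo-4-(3,5-dibromo-1H-indol-1-yl)-7-methoxy-1H-indole F6. One equivalent of NBS in DMF at 0 °C should then brominate C3, so the route is rejoined at 10.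

Step 2. Displacement by a hindered, electron-poor aniline may be slow. Condensation at the aldehyde and self-arylation at the nitro-activated C–Br bond may compete during the long heating. The fallback swaps the formyl activator for a group that tolerates a preformed anilide and unveils the aldehyde afterwards. It sets out from 2, which is deprotonated with LiN(SiMe3)2 (2.2 equiv) in THF at −78 °C. Treatment with commercial 5-bromo-2-fluorobenzonitrile (N#Cc1cc(Br)ccc1F) and warming to rt should give 5-bromo-2-[(2-bromo-4-methoxy-5-nitrophenyl)amino]benzonitrile F7. Partial reduction with i-Bu2AlH (2.5 equiv) in CH2Cl2 at −78 °C, where the nitroarene should be spared, is followed by hydrolysis of the imine with aq HCl. This rejoins the route at 4.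

Further compounds
F1 | step 4 | 2-bromo-N-[4-bromo-2-(2-methoxyvinyl)phenyl]-4-methoxy-5-nitroaniline (E/Z mixture) | COC=Cc1cc(Br)ccc1Nc1cc([N+](=O)[O-])c(OC)cc1Br
F2 | step 5 | 3,5-dibromo-1-(2-bromo-4-methoxy-5-nitrophenyl)-1H-indole | COc1cc(Br)c(-n2cc(Br)c3cc(Br)ccc32)cc1[N+](=O)[O-]
F3 | step 5 | 4-bromo-5-(3,5-dibromo-1H-indol-1-yl)-2-methoxyaniline | COc1cc(Br)c(-n2cc(Br)c3cc(Br)ccc32)cc1N
F4 | step 5 | 4-bromo-3-(3,5-dibromo-1H-indol-1-yl)-2-iodo-6-methoxyaniline | COc1cc(Br)c(-n2cc(Br)c3cc(Br)ccc32)c(I)c1N
F5 | step 5 | 4-bromo-3-(3,5-dibromo-1H-indol-1-yl)-6-methoxy-2-[(trimethylsilyl)ethynyl]aniline | COc1cc(Br)c(-n2cc(Br)c3cc(Br)ccc32)c(C#C[Si](C)(C)C)c1N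
F6 | step 5 | 5-bromo-4-(3,5-dibromo-1H-indol-1-yl)-7-methoxy-1H-indole | COc1cc(Br)c(-n2cc(Br)c3cc(Br)ccc32)c2cc[nH]c12
F7 | step 2 | 5-bromo-2-[(2-bromo-4-methoxy-5-nitrophenyl)amino]benzonitrile | COc1cc(Br)c(Nc2ccc(Br)cc2C#N)cc1[N+](=O)[O-]
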